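**Retrosynthetic overview**
1. The target is 2-[(2S,12S)-2,12-diacetoxytridecyl]-4,6-dihydroxybenzoic acid (side chain numbered from the benzylic carbon C1′). It is disconnected at the side-chain C2′–C3′ bond, between the acetoxy-bearing carbon and the first chain methylene.
2. That bond is formed by a four-component nickel-hydride coupling of an arylacetaldehyde, acetyl bromide, a terminal olefin and a hydrosilane. In one operation it joins the fragments, sets C2′ (S) under ligand control and installs the C2′ acetate.
3. Enabling feature: C2′ is an O-acyl sp3 carbon flanked by two CH2 groups (the ester of a dialkyl carbinol). It can therefore be generated as an α-acetoxyalkyl radical from an achiral aldehyde, and the activating acetate is part of the target and stays.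
4. The olefin partner carries C12′ (S) from (S)-2-methyloxirane. The carboxyl carbon is held at its lowest oxidation level (ring C–H ortho to the side chain, para to one oxygen) and added after the coupling by formylation and oxidation.
5. No ring is formed: the benzene ring is bought as 3,5-bis(benzyloxy)benzaldehyde, and hydrogenolysis of the two benzyl ethers ends the route.

Key step: step 5

Assumption: the bis(oxazoline) antipode written in step 5, (S,S)-Ph-BOX = (4S,4′S)-2,2′-(propane-2,2-diyl)bis(4-phenyl-4,5-dihydro-1,3-oxazole), is taken as the one that delivers the (S)-ester at C2′. Its sense should be fixed in a model coupling; if it proves opposite, the (R,R) antipode is used and nothing else changes.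

**Step 1**
Reactants: 1 3,5-bis(benzyloxy)benzaldehyde
Product: 2 1,3-bis(benzyloxy)-5-(2-methoxyethenyl)benzene (E/Z mixture)
Conditions: Ph3P(CH2OMe)Cl, KOt-Bu, THF, 0 °C → rt
Reagents that add atoms: (methoxymethyl)triphenylphosphonium chloride, COC[P+](c1ccccc1)(c1ccccc1)c1ccccc1.[Cl-]
Why: Wittig olefination of a non-enolisable aryl aldehyde with the methoxymethylene ylide should give the one-carbon-homologated enol ether; the olefin geometry is irrelevant because both isomers hydrolyse to the same aldehyde.

**Step 2**
Reactants: 2 1,3-bis(benzyloxy)-5-(2-methoxyethenyl)benzene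
Product: 3 2-[3,5-bis(benzyloxy)phenyl]acetaldehyde
Conditions: HCO2H (88% aq), CH2Cl2, rt; used at once
Reagents that add atoms: water, O
Why: Acid-catalysed enol ether hydrolysis (protonation at the styrenic carbon, then collapse of the hemiacetal) should unmask the arylacetaldehyde under conditions that leave aryl benzyl ethers intact.

**Step 3**
Reactants: 4 8-bromooct-1-ene; 5 (S)-2-methyloxirane
Product: 7 (S)-undec-10-en-2-ol, via oct-7-en-1-ylmagnesium bromide 6 (not isolated)
Conditions: Mg, THF, rt; then CuI (10 mol %), 5, THF, −30 → 0 °C; aq NH4Cl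
Reagents that add atoms: none
Why: CuI-catalysed Grignard opening of a terminal epoxide proceeds by SN2 attack at the unsubstituted CH2, so the C–O stereocentre of 5 is untouched and becomes the (S)-carbinol that is C12′ of the target.

**Step 4**
Reactants: 7 (S)-undec-10-en-2-ol
Product: 8 (S)-undec-10-en-2-yl acetate
Conditions: Ac2O, pyridine, DMAP (cat.), CH2Cl2, rt
Reagents that add atoms: acetic anhydride, CC(=O)OC(C)=O
Why: DMAP-catalysed O-acylation of a secondary alcohol breaks no bond at the stereocentre, so the (S) configuration is retained.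

**Step 5**
Reactants: 3 2-[3,5-bis(benzyloxy)phenyl]acetaldehyde; 8 (S)-undec-10-en-2-yl acetate
Product: 10 (2S,12S)-1-[3,5-bis(benzyloxy)phenyl]tridecane-2,12-diyl diacetate, via racemic 2-[3,5-bis(benzyloxy)phenyl]-1-bromoethyl acetate 9 (not isolated)
Conditions: AcBr, CH2Cl2, −10 °C → rt, evaporate; then 8, NiBr2·glyme (10 mol %), (S,S)-Ph-BOX (12 mol %), (EtO)2MeSiH, K3PO4·H2O, DMA/THF, 0 °C → rt
Reagents that add atoms: acetyl bromide, CC(=O)Br
Why: Acetyl bromide adds across the aldehyde C=O to give the racemic 1-bromoalkyl acetate 9; monovalent nickel abstracts its bromine to give a planar α-acetoxyalkyl radical, so both enantiomers of 9 converge, while a nickel hydride formed from the silane inserts the terminal olefin of 8 anti-Markovnikov to give a primary alkylnickel that captures the radical and reductively eliminates from trivalent nickel, forming the C2–C3 bond of the tridecane chain. The closest known reaction type is the nickel-hydride enantioconvergent hydroalkylation of terminal olefins with racemic 1-bromoalkyl esters, including its four-component form from aldehyde, acyl bromide, olefin and hydrosilane. No ring is closed. The new stereocentre at C2 is controlled by the chiral bis(oxazoline)nickel complex, to which the acetate carbonyl of the radical fragment can bind, and the ligand antipode is chosen to give (S); C12 comes unchanged from 8. The step needs linear regioselectivity, which the unactivated monosubstituted olefin secures, enantioselectivity at a carbon flanked by two CH2 groups, for which the ester group is the differentiating handle, and chemoselectivity, which rests on the inertness of aryl benzyl ethers and the remote acetate toward nickel hydride at or below room temperature.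

**Step 6**
Reactants: 10 (2S,12S)-1-[3,5-bis(benzyloxy)phenyl]tridecane-2,12-diyl diacetate
Product: 12 (2S,12S)-1-[3,5-bis(benzyloxy)-2-formylphenyl]tridecane-2,12-diyl diacetate, via aryl iminium chloride 11 (not isolated)
Conditions: POCl3, DMF, 0 → 60 °C; then aq NaOAc, rt
Reagents that add atoms: N,N-dimethylformamide, CN(C)C=O; water, O
Why: Vilsmeier–Haack formylation (electrophilic aromatic substitution) should take place at one of the two equivalent ring positions ortho to the side chain and para to a benzyloxy group, which are more accessible than the position between the two benzyloxy groups; the acetates are inert to the chloroiminium reagent and the iminium salt is hydrolysed on work-up.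

**Step 7**
Reactants: 12 (2S,12S)-1-[3,5-bis(benzyloxy)-2-formylphenyl]tridecane-2,12-diyl diacetate
Product: 13 2,4-bis(benzyloxy)-6-[(2S,12S)-2,12-diacetoxytridecyl]benzoic acid
Conditions: NaClO2, NaH2PO4, 2-methylbut-2-ene, t-BuOH/THF/H2O, 0 °C → rt
Reagents that add atoms: sodium chlorite, [Na+].[O-]Cl=O
Why: Pinnick oxidation converts the hindered, electron-rich benzaldehyde into the acid in buffered medium, with 2-methylbut-2-ene trapping hypochlorous acid so that the ring is not chlorinated and the acetates and stereocentres are untouched.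

**Step 8**
Reactants: 13 2,4-bis(benzyloxy)-6-[(2S,12S)-2,12-diacetoxytridecyl]benzoic acid
Product: 14 2-[(2S,12S)-2,12-diacetoxytridecyl]-4,6-dihydroxybenzoic acid
Conditions: H2 (1 atm), Pd/C (10 wt %), EtOAc, rt
Reagents that add atoms: none
Why: Hydrogenolysis of the two aryl benzyl ethers over Pd/C at neutral pH should release both phenols without touching the secondary acetates, which are homobenzylic and not benzylic, the carboxylic acid or either stereocentre.

**Compound list**
1 | 3,5-bis(benzyloxy)benzaldehyde | O=Cc1cc(OCc2ccccc2)cc(OCc2ccccc2)c1 | starting material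
2 | 1,3-bis(benzyloxy)-5-(2-methoxyethenyl)benzene (E/Z mixture) | COC=Cc1cc(OCc2ccccc2)cc(OCc2ccccc2)c1 | intermediate
3 | 2-[3,5-bis(benzyloxy)phenyl]acetaldehyde | O=CCc1cc(OCc2ccccc2)cc(OCc2ccccc2)c1 | intermediate
4 | 8-bromooct-1-ene | C=CCCCCCCBr | starting material
5 | (S)-2-methyloxirane | C[C@H]1CO1 | starting material
6 | oct-7-en-1-ylmagnesium bromide | C=CCCCCCC[Mg]Br | intermediate
7 | (S)-undec-10-en-2-ol | C=CCCCCCCC[C@H](C)O | intermediate
8 | (S)-undec-10-en-2-yl acetate | C=CCCCCCCC[C@H](C)OC(C)=O | intermediate
9 | racemic 2-[3,5-bis(benzyloxy)phenyl]-1-bromoethyl acetate | CC(=O)OC(Br)Cc1cc(OCc2ccccc2)cc(OCc2ccccc2)c1 | intermediate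
10 | (2S,12S)-1-[3,5-bis(benzyloxy)phenyl]tridecane-2,12-diyl diacetate | CC(=O)O[C@@H](CCCCCCCCC[C@H](C)OC(C)=O)Cc1cc(OCc2ccccc2)cc(OCc2ccccc2)c1 | intermediate
11 | {2,4-bis(benzyloxy)-6-[(2S,12S)-2,12-diacetoxytridecyl]benzylidene}dimethyliminium chloride | CC(=O)O[C@@H](CCCCCCCCC[C@H](C)OC(C)=O)Cc1cc(OCc2ccccc2)cc(OCc2ccccc2)c1C=[N+](C)C.[Cl-] | intermediate
12 | (2S,12S)-1-[3,5-bis(benzyloxy)-2-formylphenyl]tridecane-2,12-diyl diacetate | CC(=O)O[C@@H](CCCCCCCCC[C@H](C)OC(C)=O)Cc1cc(OCc2ccccc2)cc(OCc2ccccc2)c1C=O | intermediate
13 | 2,4-bis(benzyloxy)-6-[(2S,12S)-2,12-diacetoxytridecyl]benzoic acid | CC(=O)O[C@@H](CCCCCCCCC[C@H](C)OC(C)=O)Cc1cc(OCc2ccccc2)cc(OCc2ccccc2)c1C(=O)O | intermediate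
14 | 2-[(2S,12S)-2,12-diacetoxytridecyl]-4,6-dihydroxybenzoic acid | CC(=O)O[C@@H](CCCCCCCCC[C@H](C)OC(C)=O)Cc1cc(O)cc(O)c1C(=O)O | target

**Step count and risks**
Total steps: 8. Longest linear sequence: 6 (steps 1, 2, 5, 6, 7, 8; the olefin branch, steps 3, 4, 5, 6, 7, 8, is equally long).

Steps most likely to fail:

Step 5. The bromo ester may lose HBr under the basic phosphate toward the aryl-conjugated enol acetate, the nickel hydride may reduce the C–Br bond directly, and catalyst control at C2 may be incomplete, which would give a diastereomer mixture that is hard to separate because the two stereocentres are remote. The fallback sets out from 8 and 3 and comes back at 10, forming the same bond by a catalyst-controlled carbonyl addition. Hydroboration of 8 with Et2BH should give (S)-11-(diethylboranyl)undecan-2-yl acetate F1. Boron–zinc exchange with Et2Zn, with BEt3 removed in vacuo, should give bis[(10S)-10-acetoxyundecyl]zinc F2. Addition of this to 3 with Ti(OiPr)4 and catalytic (1R,2R)-1,2-bis(trifluoromethanesulfonamido)cyclohexane in toluene at −20 °C, with attack expected on the Si face, should give (2S,12S)-13-[3,5-bis(benzyloxy)phenyl]-12-hydroxytridecan-2-yl acetate F3. Acetylation (Ac2O, pyridine, DMAP) returns 10.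

Step 6. Formylation may be slow at the hindered position next to the side chain, or may go in part to the position between the two benzyloxy groups. The fallback sets out from 10 and comes back at 14, replacing formylation and oxidation by halogenation and carbonylation. Bromination with NBS in MeCN at 0 °C, which is expected to be highly selective for the position para to a benzyloxy group and ortho to the chain, should give (2S,12S)-1-[3,5-bis(benzyloxy)-2-bromophenyl]tridecane-2,12-diyl diacetate F4. Carbonylation with Pd(OAc)2 and Xantphos (CO 1 atm, BnOH, Et3N, toluene, 90 °C) should give benzyl 2,4-bis(benzyloxy)-6-[(2S,12S)-2,12-diacetoxytridecyl]benzoate F5. Hydrogenolysis over Pd/C then removes all three benzyl groups and gives 14 directly.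

Step 2. The enolisable, electron-rich arylacetaldehyde may self-condense (aldol) under the acidic hydrolysis, or the hydrolysis may stall. The fallback sets out from 1 and comes back at 3, releasing the aldehyde by a neutral oxidation. Methylenation (Ph3PCH3Br, KOt-Bu, THF) should give 1,3-bis(benzyloxy)-5-ethenylbenzene F6. Hydroboration with 9-BBN should give 9-{2-[3,5-bis(benzyloxy)phenyl]ethyl}-9-borabicyclo[3.3.1]nonane F7, and oxidation (NaOH, H2O2) should give 2-[3,5-bis(benzyloxy)phenyl]ethanol F8. Dess–Martin periodinane with NaHCO3 in CH2Cl2 then delivers 3.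

**Further compounds**
F1 | step 5 | (S)-11-(diethylboranyl)undecan-2-yl acetate | CCB(CC)CCCCCCCCC[C@H](C)OC(C)=O
F2 | step 5 | bis[(10S)-10-acetoxyundecyl]zinc | CC(=O)O[C@@H](C)CCCCCCCCC[Zn]CCCCCCCCC[C@H](C)OC(C)=O
F3 | step 5 | (2S,12S)-13-[3,5-bis(benzyloxy)phenyl]-12-hydroxytridecan-2-yl acetate | CC(=O)O[C@@H](C)CCCCCCCCC[C@H](O)Cc1cc(OCc2ccccc2)cc(OCc2ccccc2)c1
F4 | step 6 | (2S,12S)-1-[3,5-bis(benzyloxy)-2-bromophenyl]tridecane-2,12-diyl diacetate | CC(=O)O[C@@H](CCCCCCCCC[C@H](C)OC(C)=O)Cc1cc(OCc2ccccc2)cc(OCc2ccccc2)c1Br
F5 | step 6 | benzyl 2,4-bis(benzyloxy)-6-[(2S,12S)-2,12-diacetoxytridecyl]benzoate | CC(=O)O[C@@H](CCCCCCCCC[C@H](C)OC(C)=O)Cc1cc(OCc2ccccc2)cc(OCc2ccccc2)c1C(=O)OCc1ccccc1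
F6 | step 2 | 1,3-bis(benzyloxy)-5-ethenylbenzene | C=Cc1cc(OCc2ccccc2)cc(OCc2ccccc2)c1
F7 | step 2 | 9-{2-[3,5-bis(benzyloxy)phenyl]ethyl}-9-borabicyclo[3.3.1]nonane | C1CC2CCCC(C1)B2CCc3cc(OCc4ccccc4)cc(OCc4ccccc4)c3
F8 | step 2 | 2-[3,5-bis(benzyloxy)phenyl]ethanol | OCCc1cc(OCc2ccccc2)cc(OCc2ccccc2)c1
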